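## Analysis of the target

β-HIVS 16 is a naphthazarin (5,8-dihydroxy-1,4-naphthoquinone; ring A = C1–C4 with C4a and C8a, ring B = C5–C8) carrying at C2 the chain C1'(O-acyl)–C2'H2–C3'H=C4'(CH3)2, whose C1' oxygen is esterified by 3-hydroxy-3-methylbutanoic acid 11. C1' is the only stereocenter and is (R), as in the parent alcohol shikonin; with no second stereocenter to relay from, its configuration must come from a reagent or catalyst. The core is redox-active, electrophilic and tautomeric, so that rings A and B swap the quinone and hydroquinone roles by proton shift. The C1'–O ester bond ionises easily while the ring system is electron-rich and is expelled from the reduced (hydroquinone) form. The C3'=C4' alkene cyclises onto a free C1' hydroxyl under acid, and the tertiary β-hydroxy ester can dehydrate. Three things make the synthesis hard: a naphthazarin protection that comes off without strong Lewis acids, attachment of the prenyl terminus next to the carbinol without the branched dimethylallyl isomer, and absolute control at a benzylic carbinol carbon. The plan treats C1' and C2' as a two-carbon vinyl unit inserted between C2 of ring A, which acts as the aryl nucleophile, and C3', which arrives as a 2-methylpropenyl electrophile. C2–C1' and C2'–C3' then form in one catalytic event, and C1' keeps a boron atom that later becomes the oxygen.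

## Retrosynthetic reasoning

16 ⇒ 15. The last operation cuts only heteroatom bonds: the two aryl O–CH2 acetal bonds and the O–Si bond of the tertiary alcohol. It is placed last because the free naphthazarin would not survive organometallic or oxidative steps. By then the C1' oxygen is acylated, which blocks the acid-induced cyclisation onto C3'=C4'. The forward step must remove three protecting groups with dilute acid and leave the ester, the alkene and the tertiary alcohol untouched.

15 ⇒ 14. This is a redox disconnection: one bis-acetal ring of the tetra-ether is the latent quinone. Oxidation comes before the acid step because a C1' ester on the electron-rich naphthalene 14 would ionise in acid, whereas a quinone in the ring system deactivates that position. The choice of ring is not critical. 15 has the quinone in ring B, and a quinone in ring A would lead, once the acetals are gone, to the same tautomeric naphthazarin 16.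

14 ⇒ 10 + 13. The acyl C–O bond is cut. At the stage of 10 the C1' hydroxyl is the only free hydroxyl, so no selectivity is needed. The acid partner 13 is reached from 11 through 12. Its tertiary hydroxyl is silylated so that the activated acid can neither oligomerise nor dehydrate.

10 ⇒ 9 ⇒ 8 + 5, and 8 ⇒ 7 + 6. C2–C1' and C2'–C3' are cut together, after exchanging the C1' oxygen for boron. Cutting C1'–C2' instead would call for a prenyl nucleophile adding to an arene carbaldehyde, which delivers the branched isomer. Cutting only C2–C1' would need a separate carbonyl reduction to set C1'. The chosen cut gives three achiral pieces, namely aryllithium 7, vinylboronate 6 and alkenyl triflate 5. The forward reaction has to join them with catalyst-controlled face selection at the vinyl group and then replace boron by oxygen with retention.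

7 ⇒ 3 ⇒ 1, and 5 ⇒ 4. The C2–Li bond comes from acetal-directed C–H lithiation of 3. All four ring CH positions of 3 are equivalent, so one aryllithium results, and it is halide-free. Tetra-ether 3 comes from naphthazarin 1 by reduction to 2 and fourfold O-alkylation. Triflate 5 is the enol triflate of aldehyde 4.

## Alternatives that were turned down

Alternative 1: Ring A is disconnected at C1–C8a and C4–C4a into a symmetrical aryne, released from bromoarene A3, and the 3-substituted furan A2 that already holds the silyl-protected (R)-carbinol chain. In the forward step lithium 2,2,6,6-tetramethylpiperidide removes the proton next to bromine in A3, the aryne forms and adds across C2 and C5 of A2, and oxanorbornadiene A1 results as both bridgehead epimers. The aryne is symmetrical, so the cycloaddition has no regiochemical question, and it needs no chiral catalyst. On robustness of the key step it is stronger than the chosen route, whose catalyst must accept an untried aryl group. Against it, A1 carries one bridging oxygen for the two positions C1 and C4. Acid opening to a naphthol and a second oxidation are therefore needed, and the cation formed on opening sits next to the allylic silyloxy carbon C1', which invites elimination. The stereocenter is not made in the key step, and building A2 meets the same prenyl transposition problem or costs a ketone formation and an asymmetric reduction. About ten steps result against seven. The chosen route starts with all four oxygens in place and makes C1' together with both C–C bonds.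

Alternative 2: Ring A is disconnected at C4–C4a, leading back to the 4-aryl-4-hydroxycyclobutenone A5. On heating, A5 opens by 4π electrocyclic ring opening to an arylvinylketene, whose ketene carbon closes onto the free ortho carbon (6π electrocyclisation), and tautomerisation gives hydroquinone A4. Ring A arrives at the hydroquinone level with the side chain fixed at C2, so a mild oxidant gives the quinone with no ring-selectivity question. On this point it is stronger than the chosen route, which instead relies on the two possible dialkoxyquinones converging on one naphthazarin. Against it, A5 needs an unsymmetrical cyclobutenedione with hydrogen on one vinylic carbon and the chiral chain on the other, made over several steps with the stereocenter prepared beforehand. The aryl nucleophile must also choose between two different carbonyl groups. The alkyl acetal at C1' of A4 needs stronger acid than the aryl acetals, which exposes the homoallylic alcohol to cyclisation. About eleven steps are expected against seven, and the stereocenter lies outside the key step, whereas the chosen route creates it in the bond-forming event itself.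

Alternative 3: Ring A is disconnected at C3–C4, C1–C2 and C1–C8a into the aryl(methoxy)carbene complex A7, the chiral propargylic silyl ether A8 and one carbonyl ligand. On gentle heating, loss of CO, alkyne insertion with the larger substituent next to the CO-derived carbon, CO insertion and electrocyclisation give naphthol A6. The oxygen pattern of ring A is regiodefined and the C1–OH/C4–OMe ring is oxidised to the quinone under mild conditions. Here too ring selectivity is secured better than in the chosen route. Against it stand stoichiometric chromium, possible chelation of the ortho acetal oxygen of A7 to chromium, and side products favoured by propargylic oxygen. A8 needs a separate enantioselective synthesis of three to four steps, and three kinds of protecting group are involved. About eleven steps are expected against seven, and the stereocenter again lies outside the key step.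

Key step: step 3

Assumptions: Naphthazarin numbering (C1–C8, primed chain atoms) is used throughout. The two naphthazarin tautomers interconvert rapidly and are treated as one compound, drawn as in the target. The antipode of the ferrocenyl bisphosphine that gives the (R) boronic ester is to be fixed by a trial run; the mirror-image ligand is used if the sense is reversed.

## Route

Step 1
Reactants: 1 naphthazarin (5,8-dihydroxynaphthalene-1,4-dione)
Product: 3 1,4,5,8-tetrakis(methoxymethoxy)naphthalene, via leuconaphthazarin 2 (not isolated)
Conditions: Na2S2O4, EtOAc/H2O, rt, Ar; crude 2, then NaH (excess), MOMCl, DMF, 0 °C → rt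
Reagents that add atoms: chloromethyl methyl ether (MOMCl), COCCl
Why: Dithionite reduces the quinone to the tetrol 2 (handled as its 2,3-dihydro diketo tautomer); excess NaH gives the aromatic tetra-phenoxide, which the hard electrophile MOMCl alkylates on oxygen (Williamson etherification). No stereocenter is involved.

Step 2
Reactants: 4 isobutyraldehyde (2-methylpropanal)
Product: 5 2-methylprop-1-en-1-yl trifluoromethanesulfonate
Conditions: Tf2O, 2,6-di-tert-butyl-4-methylpyridine, CH2Cl2, 0 °C → reflux; distillation
Reagents that add atoms: trifluoromethanesulfonic anhydride (Tf2O), O=S(=O)(OS(=O)(=O)C(F)(F)F)C(F)(F)F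
Why: O-Sulfonylation of the aldehyde followed by loss of the α-proton to the hindered, non-nucleophilic pyridine gives the enol triflate (enol triflation of an enolisable aldehyde). The alkene is symmetrically substituted at its far carbon, so no E/Z question arises.

Step 3
Reactants: 3 1,4,5,8-tetrakis(methoxymethoxy)naphthalene; 6 vinylboronic acid pinacol ester (2-ethenyl-4,4,5,5-tetramethyl-1,3,2-dioxaborolane); 5 2-methylprop-1-en-1-yl trifluoromethanesulfonate
Product: 10 (1R)-4-methyl-1-[1,4,5,8-tetrakis(methoxymethoxy)naphthalen-2-yl]pent-3-en-1-ol, via aryllithium 7 (not isolated), via lithium boronate 8 (not isolated), via boronic ester 9 (not isolated)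
Conditions: n-BuLi (0.95 equiv relative to 3), THF, 0 °C; 6, −78 °C → rt; Pd(OAc)2 (2 mol %), 1,1'-bis[bis(4-methoxy-3,5-dimethylphenyl)phosphino]-2,2'-bis[α-(dimethylamino)benzyl]ferrocene (single enantiomer, 2.4 mol %), 5, THF, 60 °C; then 3 M NaOH, 30% H2O2, 0 °C → rt
Reagents that add atoms: hydrogen peroxide, OO
Why: Acetal-directed ortho-lithiation of 3 (the C1 acetal oxygens guide n-BuLi to C2; all four ring CH positions are equivalent, and the slight deficit of base leaves no free alkyllithium) gives halide-free 7, which adds to the vacant boron orbital of 6 to form the four-coordinate boronate 8. Zerovalent palladium inserts into the C–O bond of triflate 5, and the resulting cationic alkenyl complex of divalent palladium coordinates the vinyl group of 8; this triggers a 1,2-metallate shift in which the aryl group moves from boron to C1' on the face opposite the metal as C2' becomes bound to palladium, and reductive elimination then forges C2'–C3' and releases 9. The closest known reaction type is the palladium-catalysed enantioselective conjunctive cross-coupling of aryllithium-derived vinylboronates with alkenyl triflates, applied here to an electron-rich aryl group with one ortho alkoxy substituent. No ring is closed. C1' is set by the chiral bisphosphine on palladium, which selects the face of the bound vinyl group (catalyst control, no other stereocenter being present), and the stereospecific anti migration transfers that choice to carbon; alkaline H2O2 then exchanges boron for oxygen with retention, so (R)-9 gives (R)-10. The step needs the metallate shift to outrun direct aryl transfer from boron to palladium and β-hydride elimination; the wide-bite-angle ligand, the triflate leaving group (a cationic, alkene-seeking metal centre), the absence of halide and the good migrating ability of the electron-rich aryl group secure this. Regiochemistry is inherent, because the aryl group can only arrive at the boron-bearing carbon and the 2-methylpropenyl group keeps its sp2 attachment point, so no branched dimethylallyl isomer can form.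

Step 4
Reactants: 11 3-hydroxy-3-methylbutanoic acid
Product: 13 3-methyl-3-[(triethylsilyl)oxy]butanoic acid, via triethylsilyl ester 12 (not isolated)
Conditions: TESOTf (2.3 equiv), 2,6-lutidine, CH2Cl2, 0 °C → rt; then K2CO3, MeOH/THF/H2O, 0 °C; work-up at pH 5
Reagents that add atoms: triethylsilyl trifluoromethanesulfonate (TESOTf), CC[Si](CC)(CC)OS(=O)(=O)C(F)(F)F
Why: The silyl triflate silylates both the carboxyl and the hindered tertiary hydroxyl; the silyl ester is far more labile than the tertiary silyl ether and is cleaved selectively by mild basic solvolysis (silylation, then chemoselective silyl ester hydrolysis).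

Step 5
Reactants: 10 (1R)-4-methyl-1-[1,4,5,8-tetrakis(methoxymethoxy)naphthalen-2-yl]pent-3-en-1-ol; 13 3-methyl-3-[(triethylsilyl)oxy]butanoic acid
Product: 14 (1R)-4-methyl-1-[1,4,5,8-tetrakis(methoxymethoxy)naphthalen-2-yl]pent-3-en-1-yl 3-methyl-3-[(triethylsilyl)oxy]butanoate
Conditions: DCC, DMAP, CH2Cl2, 0 °C → rt
Reagents that add atoms: none
Why: Steglich esterification under neutral conditions acylates the only free hydroxyl; the C1'–O bond is not broken, so the (R) configuration is kept, and the silyl ether prevents self-condensation or dehydration of the activated acid.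

Step 6
Reactants: 14 (1R)-4-methyl-1-[1,4,5,8-tetrakis(methoxymethoxy)naphthalen-2-yl]pent-3-en-1-yl 3-methyl-3-[(triethylsilyl)oxy]butanoate
Product: 15 (1R)-1-[1,4-bis(methoxymethoxy)-5,8-dioxo-5,8-dihydronaphthalen-2-yl]-4-methylpent-3-en-1-yl 3-methyl-3-[(triethylsilyl)oxy]butanoate
Conditions: (NH4)2Ce(NO3)6 (2.5 equiv), MeCN/H2O, 0 °C, short reaction time
Reagents that add atoms: none
Why: Two one-electron oxidations by tetravalent cerium turn one bis-acetal ring into the quinone while its two methoxymethyl groups leave as oxocarbenium ions that water traps (oxidative dealkylation of a hydroquinone diether). Ring B is unsubstituted, less hindered and not deactivated by the acyloxyalkyl group, so it should be the ring oxidised, giving 15; attack on ring A would not be a loss, because that ring isomer would end as the same naphthazarin under the conditions of step 7. Loss of the silyl group in the acidic medium would be harmless.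

Step 7
Reactants: 15 (1R)-1-[1,4-bis(methoxymethoxy)-5,8-dioxo-5,8-dihydronaphthalen-2-yl]-4-methylpent-3-en-1-yl 3-methyl-3-[(triethylsilyl)oxy]butanoate
Product: 16 β-HIVS, (1R)-1-(5,8-dihydroxy-1,4-dioxo-1,4-dihydronaphthalen-2-yl)-4-methylpent-3-en-1-yl 3-hydroxy-3-methylbutanoate
Conditions: TFA/CH2Cl2/H2O (10:88:2), 0 °C; NaHCO3 work-up
Reagents that add atoms: none
Why: The aryl acetals lie peri to the quinone carbonyls and are cleaved by dilute acid (acetal hydrolysis driven by the hydrogen-bonded phenols formed), and the same medium removes the tertiary silyl ether. The C1' ester sits on a ring deactivated by the fused quinone carbonyls and blocks cyclisation onto the alkene, so C1' is untouched, and proton shift between the two rings gives the target tautomer 16.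

## Compound list

1 | naphthazarin (5,8-dihydroxynaphthalene-1,4-dione) | O=C1C=CC(=O)c2c(O)ccc(O)c12 | starting material
2 | leuconaphthazarin (naphthalene-1,4,5,8-tetrol, in equilibrium with its 2,3-dihydro diketo tautomer) | Oc1ccc(O)c2c(O)ccc(O)c12 | intermediate
3 | 1,4,5,8-tetrakis(methoxymethoxy)naphthalene | COCOc1ccc(OCOC)c2c(OCOC)ccc(OCOC)c12 | intermediate
4 | isobutyraldehyde (2-methylpropanal) | CC(C)C=O | starting material
5 | 2-methylprop-1-en-1-yl trifluoromethanesulfonate | CC(C)=COS(=O)(=O)C(F)(F)F | intermediate
6 | vinylboronic acid pinacol ester (2-ethenyl-4,4,5,5-tetramethyl-1,3,2-dioxaborolane) | C=CB1OC(C)(C)C(C)(C)O1 | starting material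
7 | [1,4,5,8-tetrakis(methoxymethoxy)naphthalen-2-yl]lithium | [Li]c1cc(OCOC)c2c(OCOC)ccc(OCOC)c2c1OCOC | intermediate
8 | lithium ethenyl(pinacolato)[1,4,5,8-tetrakis(methoxymethoxy)naphthalen-2-yl]borate | [Li+].C=C[B-]1(OC(C)(C)C(C)(C)O1)c1cc(OCOC)c2c(OCOC)ccc(OCOC)c2c1OCOC | intermediate
9 | 4,4,5,5-tetramethyl-2-{(1R)-4-methyl-1-[1,4,5,8-tetrakis(methoxymethoxy)naphthalen-2-yl]pent-3-en-1-yl}-1,3,2-dioxaborolane | CC(C)=CC[C@@H](B1OC(C)(C)C(C)(C)O1)c1cc(OCOC)c2c(OCOC)ccc(OCOC)c2c1OCOC | intermediate
10 | (1R)-4-methyl-1-[1,4,5,8-tetrakis(methoxymethoxy)naphthalen-2-yl]pent-3-en-1-ol | CC(C)=CC[C@@H](O)c1cc(OCOC)c2c(OCOC)ccc(OCOC)c2c1OCOC | intermediate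
11 | 3-hydroxy-3-methylbutanoic acid | CC(C)(O)CC(=O)O | starting material
12 | triethylsilyl 3-methyl-3-[(triethylsilyl)oxy]butanoate | CC[Si](CC)(CC)OC(=O)CC(C)(C)O[Si](CC)(CC)CC | intermediate
13 | 3-methyl-3-[(triethylsilyl)oxy]butanoic acid | CC[Si](CC)(CC)OC(C)(C)CC(=O)O | intermediate
14 | (1R)-4-methyl-1-[1,4,5,8-tetrakis(methoxymethoxy)naphthalen-2-yl]pent-3-en-1-yl 3-methyl-3-[(triethylsilyl)oxy]butanoate | CC(C)=CC[C@@H](OC(=O)CC(C)(C)O[Si](CC)(CC)CC)c1cc(OCOC)c2c(OCOC)ccc(OCOC)c2c1OCOC | intermediate
15 | (1R)-1-[1,4-bis(methoxymethoxy)-5,8-dioxo-5,8-dihydronaphthalen-2-yl]-4-methylpent-3-en-1-yl 3-methyl-3-[(triethylsilyl)oxy]butanoate (ring B oxidised) | CC(C)=CC[C@@H](OC(=O)CC(C)(C)O[Si](CC)(CC)CC)c1cc(OCOC)c2C(=O)C=CC(=O)c2c1OCOC | intermediate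
16 | β-HIVS, (1R)-1-(5,8-dihydroxy-1,4-dioxo-1,4-dihydronaphthalen-2-yl)-4-methylpent-3-en-1-yl 3-hydroxy-3-methylbutanoate | CC(C)=CC[C@@H](OC(=O)CC(C)(C)O)C1=CC(=O)c2c(O)ccc(O)c2C1=O | target

## Step count and least certain steps

Total: 7 steps. Longest linear sequence: 5 steps (steps 1, 3, 5, 6, 7, from naphthazarin 1); steps 2 and 4 prepare the two side components.

**Step 3 (key step).**
- The most likely failure is direct transfer of the aryl group from boron to palladium, giving simple aryl–alkenyl coupling. The ortho acetal oxygen may bind lithium or boron and slow the metallate shift, and the very electron-rich aryl group also transmetallates easily.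
- Face selection may be eroded by the ortho substituent, and the benzylic boronate may undergo protodeboronation before oxidation.
- Fallback: 3 is lithiated to 7 as in the route. 7 is acylated with N-methoxy-N,4-dimethylpent-3-enamide F1, made from commercial 4-methylpent-3-enoic acid and N,O-dimethylhydroxylamine hydrochloride with a carbodiimide. This gives the aryl ketone 4-methyl-1-[1,4,5,8-tetrakis(methoxymethoxy)naphthalen-2-yl]pent-3-en-1-one F2, worked up under neutral conditions so that the β,γ-alkene does not move into conjugation. Reduction with (+)-B-chlorodiisopinocampheylborane in THF at low temperature, the antipode that the aryl-large/alkyl-small model assigns to the (R) carbinol, returns to the route at 10.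

**Step 1.**
- The poly-anion of 2 may be re-oxidised by traces of air and etherification may stay incomplete, leaving partly protected material at the quinone level; some C-alkylation is also possible.
- Fallback: 1 is reductively acetylated (Zn dust, Ac2O, NaOAc, warm) to the air-stable naphthalene-1,4,5,8-tetrayl tetraacetate F3. In one flask under argon, NaOMe in DMF/THF frees the tetra-phenoxide without any handling of the free tetrol, and MOMCl then gives 3.

**Step 6.**
- The C1' ester bond may ionise in the acidic cerium medium before the ring system has been oxidised. Over-oxidation and incomplete loss of the second acetal of the oxidised ring are also possible. Unselective choice of ring is harmless, since both ring isomers converge in step 7.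
- Fallback: the order is changed. 10 is oxidised at the alcohol stage with (NH4)2Ce(NO3)6 in MeCN/H2O, where hydroxyl is a poor leaving group and the free carbinol should direct oxidation to ring A. This gives 2-[(1R)-1-hydroxy-4-methylpent-3-en-1-yl]-5,8-bis(methoxymethoxy)naphthalene-1,4-dione F4. Steglich esterification of F4 with 13 (DCC, DMAP, CH2Cl2) gives (1R)-1-[5,8-bis(methoxymethoxy)-1,4-dioxo-1,4-dihydronaphthalen-2-yl]-4-methylpent-3-en-1-yl 3-methyl-3-[(triethylsilyl)oxy]butanoate F5, the ring isomer that attack on ring A in step 6 would also give. The dilute acid of step 7 (TFA/CH2Cl2/H2O, 0 °C) then removes its two peri acetals and the silyl group and returns to the route at 16.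

**Step 7.**
- Acid may add across C3'=C4', dehydrate the tertiary alcohol or solvolyse the C1' ester before both acetals are gone.
- Fallback: the ester is introduced last. 10 is oxidised to the quinone alcohol F4 as described for step 6. The peri acetals are removed by chelation with MgBr2·OEt2 in CH2Cl2/Et2O, cold and briefly because the free C1' hydroxyl can add to the alkene under stronger acid, to give shikonin, 5,8-dihydroxy-2-[(1R)-1-hydroxy-4-methylpent-3-en-1-yl]naphthalene-1,4-dione F6. Steglich esterification with 13 acylates only the side-chain hydroxyl (the chelated phenols are unreactive) and gives (1R)-1-(5,8-dihydroxy-1,4-dioxo-1,4-dihydronaphthalen-2-yl)-4-methylpent-3-en-1-yl 3-methyl-3-[(triethylsilyl)oxy]butanoate F7. Buffered HF·pyridine in THF then removes the silyl group and returns to the route at 16.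

## Further compounds

F1 | step 3 | N-methoxy-N,4-dimethylpent-3-enamide | CC(C)=CCC(=O)N(C)OC
F2 | step 3 | 4-methyl-1-[1,4,5,8-tetrakis(methoxymethoxy)naphthalen-2-yl]pent-3-en-1-one | CC(C)=CCC(=O)c1cc(OCOC)c2c(OCOC)ccc(OCOC)c2c1OCOC
F3 | step 1 | naphthalene-1,4,5,8-tetrayl tetraacetate | CC(=O)Oc1ccc(OC(C)=O)c2c(OC(C)=O)ccc(OC(C)=O)c12
F4 | step 6 | 2-[(1R)-1-hydroxy-4-methylpent-3-en-1-yl]-5,8-bis(methoxymethoxy)naphthalene-1,4-dione | CC(C)=CC[C@@H](O)C1=CC(=O)c2c(OCOC)ccc(OCOC)c2C1=O
F5 | step 6 | (1R)-1-[5,8-bis(methoxymethoxy)-1,4-dioxo-1,4-dihydronaphthalen-2-yl]-4-methylpent-3-en-1-yl 3-methyl-3-[(triethylsilyl)oxy]butanoate (ring A oxidised) | CC(C)=CC[C@@H](OC(=O)CC(C)(C)O[Si](CC)(CC)CC)C1=CC(=O)c2c(OCOC)ccc(OCOC)c2C1=O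
F6 | step 7 | shikonin, 5,8-dihydroxy-2-[(1R)-1-hydroxy-4-methylpent-3-en-1-yl]naphthalene-1,4-dione | CC(C)=CC[C@@H](O)C1=CC(=O)c2c(O)ccc(O)c2C1=O
F7 | step 7 | (1R)-1-(5,8-dihydroxy-1,4-dioxo-1,4-dihydronaphthalen-2-yl)-4-methylpent-3-en-1-yl 3-methyl-3-[(triethylsilyl)oxy]butanoate | CC(C)=CC[C@@H](OC(=O)CC(C)(C)O[Si](CC)(CC)CC)C1=CC(=O)c2c(O)ccc(O)c2C1=O
A1 | alternative 1 | tert-butyl{[(1R)-1-[5,8-bis(methoxymethoxy)-1,4-dihydro-1,4-epoxynaphthalen-2-yl]-4-methylpent-3-en-1-yl]oxy}dimethylsilane (both bridgehead epimers) | CC(C)=CC[C@@H](O[Si](C)(C)C(C)(C)C)C1=CC2OC1c1c(OCOC)ccc(OCOC)c12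
A2 | alternative 1 | tert-butyl{[(1R)-1-(furan-3-yl)-4-methylpent-3-en-1-yl]oxy}dimethylsilane | CC(C)=CC[C@@H](O[Si](C)(C)C(C)(C)C)c1ccoc1
A3 | alternative 1 | 2-bromo-1,4-bis(methoxymethoxy)benzene | COCOc1ccc(OCOC)c(Br)c1
A4 | alternative 2 | 5,8-bis(methoxymethoxy)-2-[(1R)-1-(methoxymethoxy)-4-methylpent-3-en-1-yl]naphthalene-1,4-diol | CC(C)=CC[C@@H](OCOC)c1cc(O)c2c(OCOC)ccc(OCOC)c2c1O
A5 | alternative 2 | 4-[2,5-bis(methoxymethoxy)phenyl]-4-hydroxy-3-[(1R)-1-(methoxymethoxy)-4-methylpent-3-en-1-yl]cyclobut-2-en-1-one | CC(C)=CC[C@@H](OCOC)C1=CC(=O)C1(O)c1cc(OCOC)ccc1OCOC
A6 | alternative 3 | 2-{(1R)-1-[tert-butyl(dimethyl)silyloxy]-4-methylpent-3-en-1-yl}-4-methoxy-5,8-bis(methoxymethoxy)naphthalen-1-ol | CC(C)=CC[C@@H](O[Si](C)(C)C(C)(C)C)c1cc(OC)c2c(OCOC)ccc(OCOC)c2c1O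
A7 | alternative 3 | pentacarbonyl{[2,5-bis(methoxymethoxy)phenyl](methoxy)methylidene}chromium | COC(=[Cr](=C=O)(=C=O)(=C=O)(=C=O)=C=O)c1cc(OCOC)ccc1OCOC
A8 | alternative 3 | tert-butyl{[(3R)-6-methylhept-5-en-1-yn-3-yl]oxy}dimethylsilane | CC(C)=CC[C@@H](O[Si](C)(C)C(C)(C)C)C#C
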